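**Retrosynthetic overview**
1. The target is a linear trimer of three C6–C3 units (rings A, B, C) joined by two trans-2-aryl-3-(hydroxymethyl)-2,3-dihydrobenzofurans. Each is cut across its C3–C3a and O1–C2 bonds into an (E)-cinnamyl silyl ether and a 2-hydroxyarenediazonium salt.
2. Both rings are built by the same enantioselective palladium-catalysed oxyarylation. The bromine carried by the diazonium salt is inert in that step and is then converted into the next (E)-3-silyloxypropenyl chain by Suzuki–Miyaura coupling.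
3. Order of ring formation: ring A alkene 7, then the first dihydrobenzofuran (rings A–B, step 6), chain extension (step 7), the second dihydrobenzofuran on ring C (step 8: C3–C3a bond, then closure by O1–C2), chain (step 9), desilylation.
4. Enabling feature: C2 of the second dihydrobenzofuran is benzylic to ring B and para to the ring B ether oxygen (O1 of the first dihydrobenzofuran), so a C2–Pd bond ionises to a p-alkoxybenzyl cation. The phenolic oxygen of ring C sits ortho to C3a and captures it in a five-membered closure.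

Key step: step 8

Numbering: each dihydrobenzofuran is O1, C2 (aryl-bearing), C3 (CH2O-bearing), C3a, C7a; both units are (2S,3R), trans.
The pyridine–oxazoline ligand in steps 6 and 8 is used as the enantiomer that delivers the required sense of induction; step 6 (same diazonium salt, same alkene class) is the check.

**Route**

Step 1
Reactants: 1 4-bromo-2-methoxyphenol
Product: 2 4-bromo-2-methoxy-6-nitrophenol
Conditions: HNO3 (65%), AcOH, 10 °C
Reagents that add atoms: nitric acid, O[N+](=O)[O-]
Why: Electrophilic aromatic nitration; OH directs ortho, its para position is blocked by bromine and one ortho position by OMe, so the nitro group should enter C6.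

Step 2
Reactants: 2 4-bromo-2-methoxy-6-nitrophenol
Product: 3 2-amino-4-bromo-6-methoxyphenol
Conditions: H2 (1 atm), sulfided Pt/C (5% platinum on carbon), EtOAc, rt
Reagents that add atoms: none
Why: Chemoselective catalytic hydrogenation of the nitro group; sulfided platinum spares the aryl C–Br bond.

Step 3
Reactants: 3 2-amino-4-bromo-6-methoxyphenol
Product: 4 5-bromo-2-hydroxy-3-methoxybenzenediazonium tetrafluoroborate
Conditions: t-BuONO, HBF4 (48% aq), EtOH, 0 °C; precipitation with Et2O
Reagents that add atoms: tert-butyl nitrite, CC(C)(C)ON=O; tetrafluoroboric acid, [H+].F[B-](F)(F)F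
Why: Diazotisation of the aminophenol with an alkyl nitrite; the non-nucleophilic counter-ion should give a salt that precipitates and can be kept cold for steps 6 and 8.

Step 4
Reactants: 1 4-bromo-2-methoxyphenol
Product: 5 (4-bromo-2-methoxyphenoxy)triisopropylsilane
Conditions: TIPSCl, imidazole, DMF, rt
Reagents that add atoms: triisopropylsilyl chloride, CC(C)[Si](Cl)(C(C)C)C(C)C
Why: Phenol silylation; the hindered aryl silyl ether should survive the aqueous base of the three Suzuki–Miyaura steps and the buffered oxyarylations.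

Step 5
Reactants: 5 (4-bromo-2-methoxyphenoxy)triisopropylsilane; 6 (E)-tert-butyldimethyl{[3-(4,4,5,5-tetramethyl-1,3,2-dioxaborolan-2-yl)prop-2-en-1-yl]oxy}silane
Product: 7 (E)-tert-butyl({3-[3-methoxy-4-(triisopropylsilyloxy)phenyl]prop-2-en-1-yl}oxy)dimethylsilane
Conditions: PdCl2(dppf) (3 mol %), K3PO4, 1,4-dioxane/H2O (9:1), 70 °C
Reagents that add atoms: none
Why: Suzuki–Miyaura coupling of an aryl bromide with an (E)-alkenyl pinacol boronate, which proceeds with retention of alkene geometry.

Step 6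
Reactants: 7 (E)-tert-butyl({3-[3-methoxy-4-(triisopropylsilyloxy)phenyl]prop-2-en-1-yl}oxy)dimethylsilane; 4 5-bromo-2-hydroxy-3-methoxybenzenediazonium tetrafluoroborate
Product: 8 {[(2S,3R)-5-bromo-7-methoxy-2-[3-methoxy-4-(triisopropylsilyloxy)phenyl]-2,3-dihydro-1-benzofuran-3-yl]methoxy}(tert-butyl)dimethylsilane
Conditions: 4 (1.3 equiv), Pd2(dba)3 (2.5 mol %), 4-tert-butyl-2-[5-(trifluoromethyl)pyridin-2-yl]-4,5-dihydro-1,3-oxazole (6 mol %, the enantiomer that gives 2S,3R), ZnCO3, MeCN, 0 °C to rt
Reagents that add atoms: none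
Why: Proposed new method: the aryl–palladium cation formed from 4 and zerovalent palladium, bound to the chiral pyridine–oxazoline ligand, adds syn to the (E)-alkene with the aryl group at the CH2OTBS-bearing carbon (ligand-controlled Si-face attack sets C3 as R), the benzylic C–Pd bond para to the silyloxy group ionises, and the ortho phenol closes the ring anti to CH2OTBS (C2 S, trans); the closest known reaction types are the racemic Heck–Matsuda oxyarylation of (E)-1-arylpropenes with 2-hydroxyarenediazonium salts and the enantioselective Heck–Matsuda arylation of acyclic alkenes with pyridine–oxazoline-ligated palladium, and this run also confirms the sense of induction for step 8.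

Step 7
Reactants: 8 {[(2S,3R)-5-bromo-7-methoxy-2-[3-methoxy-4-(triisopropylsilyloxy)phenyl]-2,3-dihydro-1-benzofuran-3-yl]methoxy}(tert-butyl)dimethylsilane; 6 (E)-tert-butyldimethyl{[3-(4,4,5,5-tetramethyl-1,3,2-dioxaborolan-2-yl)prop-2-en-1-yl]oxy}silane
Product: 9 tert-butyl{[(E)-3-{(2S,3R)-3-[(tert-butyldimethylsilyloxy)methyl]-7-methoxy-2-[3-methoxy-4-(triisopropylsilyloxy)phenyl]-2,3-dihydro-1-benzofuran-5-yl}prop-2-en-1-yl]oxy}dimethylsilane (the tris-silyl ether of (2S,3R)-dehydrodiconiferyl alcohol)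
Conditions: PdCl2(dppf) (5 mol %), K3PO4, 1,4-dioxane/H2O (9:1), 70 °C
Reagents that add atoms: none
Why: Suzuki–Miyaura coupling at the unhindered 5-bromide para to O1; the alkene geometry is retained and neither stereocentre is base-labile.

Step 8
Reactants: 9 tris-silyl ether of (2S,3R)-dehydrodiconiferyl alcohol; 4 5-bromo-2-hydroxy-3-methoxybenzenediazonium tetrafluoroborate
Product: 10 (2S,3R)-5-{(2S,3R)-5-bromo-3-[(tert-butyldimethylsilyloxy)methyl]-7-methoxy-2,3-dihydro-1-benzofuran-2-yl}-3-[(tert-butyldimethylsilyloxy)methyl]-7-methoxy-2-[3-methoxy-4-(triisopropylsilyloxy)phenyl]-2,3-dihydro-1-benzofuran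
Conditions: 4 (1.5 equiv), Pd2(dba)3 (2.5 mol %), the pyridine–oxazoline ligand of step 6 (6 mol %, same enantiomer), ZnCO3, MeCN, 0 °C to rt
Reagents that add atoms: none
Why: Proposed new method: zerovalent palladium inserts into the C–N2 bond of 4 and the cationic aryl–palladium complex, held by the chiral pyridine–oxazoline ligand, adds syn across the (E)-alkene of 9, aryl to the CH2OTBS-bearing carbon (future C3) and palladium to the benzylic carbon (future C2), after which the C–Pd bond para to the ring B ether oxygen ionises with loss of zerovalent palladium to a p-alkoxybenzyl (quinone-methide-like) cation that the ortho phenolic oxygen of ring C captures to form the O1–C2 bond. The closest known reaction types are the racemic Heck–Matsuda oxyarylation of (E)-1-arylpropenes with 2-hydroxyarenediazonium salts, which gives trans-2-aryl-3-methyl-2,3-dihydrobenzofurans, and enantioselective Heck–Matsuda arylations of acyclic 1,2-disubstituted alkenes with pyridine–oxazoline-ligated palladium, where insertion is enantio-determining. The one ring formed, the second dihydrobenzofuran, closes in the 5-exo-trig mode by attack of oxygen on the cationic C2. C3 (R) is set by the ligand, which directs the aryl group to the Si face of the CH2OTBS-bearing alkene carbon, and C2 (S) is set by C3, because the oxygen closes anti to the CH2OTBS group (the trans product, also the thermodynamic one). The step needs regioselective insertion and C–O closure in preference to β-hydride elimination, both secured by the para-oxygen of ring B and the ortho OH of the incoming aryl group, chemoselectivity for the diazonium group over C–Br, secured by the low temperature, and catalyst control over the stereocentres of 9, which lie on the far side of ring B. Because the same catalyst made 8, any minor enantiomer of 9 should be carried mainly into a diastereomer of 10 that chromatography can remove.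

Step 9
Reactants: 10 bromide with both dihydrobenzofurans; 6 (E)-tert-butyldimethyl{[3-(4,4,5,5-tetramethyl-1,3,2-dioxaborolan-2-yl)prop-2-en-1-yl]oxy}silane
Product: 11 tetrasilyl ether of the target (three primary TBS ethers, one phenolic TIPS ether)
Conditions: PdCl2(dppf) (5 mol %), K3PO4, 1,4-dioxane/H2O (9:1), 70 °C
Reagents that add atoms: none
Why: Suzuki–Miyaura coupling as in steps 5 and 7; it installs the (E)-allylic side chain of ring C in protected form without touching the four stereocentres.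

Step 10
Reactants: 11 tetrasilyl ether of the target
Product: 12 CNP0250921.2, (E)-3-{(2S,3R)-2-[(2S,3R)-2-(4-hydroxy-3-methoxyphenyl)-3-(hydroxymethyl)-7-methoxy-2,3-dihydro-1-benzofuran-5-yl]-3-(hydroxymethyl)-7-methoxy-2,3-dihydro-1-benzofuran-5-yl}prop-2-en-1-ol
Conditions: TBAF (6 equiv), AcOH (6 equiv), THF, 0 °C to rt
Reagents that add atoms: none
Why: Fluoride-mediated cleavage of all four Si–O bonds; the acetic acid buffer keeps the liberated phenoxide from opening the p-hydroxyphenyl dihydrobenzofuran through a quinone methide, and no stereocentre or the allylic alcohol is touched.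

**Compound list**
1 | 4-bromo-2-methoxyphenol | COc1cc(Br)ccc1O | starting material
2 | 4-bromo-2-methoxy-6-nitrophenol | COc1cc(Br)cc([N+](=O)[O-])c1O | intermediate
3 | 2-amino-4-bromo-6-methoxyphenol | COc1cc(Br)cc(N)c1O | intermediate
4 | 5-bromo-2-hydroxy-3-methoxybenzenediazonium tetrafluoroborate | COc1cc(Br)cc([N+]#N)c1O.F[B-](F)(F)F | intermediate
5 | (4-bromo-2-methoxyphenoxy)triisopropylsilane | COc1cc(Br)ccc1O[Si](C(C)C)(C(C)C)C(C)C | intermediate
6 | (E)-tert-butyldimethyl{[3-(4,4,5,5-tetramethyl-1,3,2-dioxaborolan-2-yl)prop-2-en-1-yl]oxy}silane | CC(C)(C)[Si](C)(C)OC/C=C/B1OC(C)(C)C(C)(C)O1 | starting material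
7 | (E)-tert-butyl({3-[3-methoxy-4-(triisopropylsilyloxy)phenyl]prop-2-en-1-yl}oxy)dimethylsilane | COc1cc(/C=C/CO[Si](C)(C)C(C)(C)C)ccc1O[Si](C(C)C)(C(C)C)C(C)C | intermediate
8 | {[(2S,3R)-5-bromo-7-methoxy-2-[3-methoxy-4-(triisopropylsilyloxy)phenyl]-2,3-dihydro-1-benzofuran-3-yl]methoxy}(tert-butyl)dimethylsilane | COc1cc([C@H]2Oc3c(OC)cc(Br)cc3[C@@H]2CO[Si](C)(C)C(C)(C)C)ccc1O[Si](C(C)C)(C(C)C)C(C)C | intermediate
9 | tris-silyl ether of (2S,3R)-dehydrodiconiferyl alcohol (5-[(E)-3-(TBSO)prop-1-enyl] analogue of 8) | COc1cc([C@H]2Oc3c(OC)cc(/C=C/CO[Si](C)(C)C(C)(C)C)cc3[C@@H]2CO[Si](C)(C)C(C)(C)C)ccc1O[Si](C(C)C)(C(C)C)C(C)C | intermediate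
10 | bromide with both (2S,3R)-dihydrobenzofurans, ring C 5-bromo, two primary TBS ethers, phenolic TIPS ether | COc1cc([C@H]2Oc3c(OC)cc([C@H]4Oc5c(OC)cc(Br)cc5[C@@H]4CO[Si](C)(C)C(C)(C)C)cc3[C@@H]2CO[Si](C)(C)C(C)(C)C)ccc1O[Si](C(C)C)(C(C)C)C(C)C | intermediate
11 | tetrasilyl ether of the target | COc1cc([C@H]2Oc3c(OC)cc([C@H]4Oc5c(OC)cc(/C=C/CO[Si](C)(C)C(C)(C)C)cc5[C@@H]4CO[Si](C)(C)C(C)(C)C)cc3[C@@H]2CO[Si](C)(C)C(C)(C)C)ccc1O[Si](C(C)C)(C(C)C)C(C)C | intermediate
12 | CNP0250921.2 | COc1cc([C@H]2Oc3c(OC)cc([C@H]4Oc5c(OC)cc(/C=C/CO)cc5[C@@H]4CO)cc3[C@@H]2CO)ccc1O | target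

**Totals**
Total step count: 10. Longest linear sequence: 8 steps (1, 2, 3, 6, 7, 8, 9, 10).

**Steps most likely to fail**

Step 8 (Proposed new method). What may go wrong: poor facial selectivity in the migratory insertion, or β-hydride elimination outrunning the C–O closure. The fallback keeps the O1–C2 closure but separates it from the C–C bond formation and sets C3 by an Evans syn-aldol reaction; it sets out from bromide 8 (with the ring C unit drawn from 1) and comes back at 10. Bromine–lithium exchange on 8 (n-BuLi, THF, −78 °C) and DMF should give aldehyde F1. Phenol 1 is O-allylated (allyl bromide, K2CO3, acetone) to allyl ether F2, which undergoes Claisen rearrangement (N,N-diethylaniline, 190 °C) to 2-allyl-4-bromo-6-methoxyphenol F3. MOM protection (MOMCl, i-Pr2NEt) gives F4, Lemieux–Johnson cleavage (OsO4 cat., NaIO4, 2,6-lutidine) gives arylacetaldehyde F5, and Pinnick oxidation gives acid F6. Acylation of lithiated (S)-4-benzyloxazolidin-2-one through the pivaloyl mixed anhydride gives imide F7. The dibutylboron (Z)-enolate of F7 (Bu2BOTf, i-Pr2NEt, CH2Cl2, −78 °C) adds to F1 to give the syn-aldol F8, in which the auxiliary fixes the aryl-bearing α-carbon (the future C3, R after reduction). LiBH4 removes the auxiliary and gives diol F9. HCl in MeOH removes the MOM group and the TBS ether, ionises the benzylic alcohol para to the ring B oxygen and lets the freed phenol close the ring trans, giving diol F10. TBSCl and imidazole silylate both primary alcohols and give 10.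

Step 6 (Proposed new method). What may go wrong: the same loss of facial selectivity or competing β-hydride elimination, here on the simpler alkene. The fallback uses the same aldol logic, sets out from bromide 5 and comes back at 8. Bromine–lithium exchange on 5 and DMF give 3-methoxy-4-(triisopropylsilyloxy)benzaldehyde F11. The boron aldol reaction with imide F7 (made from 1 as described for step 8) gives the syn-aldol F12, LiBH4 gives diol F13, HCl in MeOH removes the MOM group and closes the trans ring to alcohol F14, and TBSCl with imidazole gives 8.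

Step 9. What may go wrong: hydrolytic loss of the phenolic silyl ether or protodeboronation of the alkenyl boronate under aqueous base on the most valuable intermediate. The fallback replaces cross-coupling by carbonyl olefination, sets out from 10 and comes back at 12. Bromine–lithium exchange on 10 and DMF give aldehyde F15. Horner–Wadsworth–Emmons olefination (triethyl phosphonoacetate, NaH, THF) gives the (E)-acrylate F16, and DIBAL-H (CH2Cl2, −78 °C) gives allylic alcohol F17. The conditions of step 10 (TBAF, AcOH) then remove the remaining three silyl groups and give 12.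

**Further compounds**
F1 | step 8 | (2S,3R)-3-[(tert-butyldimethylsilyloxy)methyl]-7-methoxy-2-[3-methoxy-4-(triisopropylsilyloxy)phenyl]-2,3-dihydro-1-benzofuran-5-carbaldehyde | COc1cc([C@H]2Oc3c(OC)cc(C=O)cc3[C@@H]2CO[Si](C)(C)C(C)(C)C)ccc1O[Si](C(C)C)(C(C)C)C(C)C
F2 | step 8 | 1-(allyloxy)-4-bromo-2-methoxybenzene | C=CCOc1ccc(Br)cc1OC
F3 | step 8 | 2-allyl-4-bromo-6-methoxyphenol | C=CCc1cc(Br)cc(OC)c1O
F4 | step 8 | 1-allyl-5-bromo-3-methoxy-2-(methoxymethoxy)benzene | C=CCc1cc(Br)cc(OC)c1OCOC
F5 | step 8 | 2-[5-bromo-3-methoxy-2-(methoxymethoxy)phenyl]acetaldehyde | O=CCc1cc(Br)cc(OC)c1OCOC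
F6 | step 8 | 2-[5-bromo-3-methoxy-2-(methoxymethoxy)phenyl]acetic acid | OC(=O)Cc1cc(Br)cc(OC)c1OCOC
F7 | step 8 | (4S)-4-benzyl-3-{[5-bromo-3-methoxy-2-(methoxymethoxy)phenyl]acetyl}-1,3-oxazolidin-2-one | O=C(Cc1cc(Br)cc(OC)c1OCOC)N1[C@@H](Cc2ccccc2)COC1=O
F8 | step 8 | (4S)-4-benzyl-3-[(2S,3S)-2-[5-bromo-3-methoxy-2-(methoxymethoxy)phenyl]-3-hydroxy-3-{(2S,3R)-3-[(tert-butyldimethylsilyloxy)methyl]-7-methoxy-2-[3-methoxy-4-(triisopropylsilyloxy)phenyl]-2,3-dihydro-1-benzofuran-5-yl}propanoyl]-1,3-oxazolidin-2-one | COc1cc([C@H]2Oc3c(OC)cc([C@@H](O)[C@@H](C(=O)N4[C@@H](Cc5ccccc5)COC4=O)c6cc(Br)cc(OC)c6OCOC)cc3[C@@H]2CO[Si](C)(C)C(C)(C)C)ccc1O[Si](C(C)C)(C(C)C)C(C)C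
F9 | step 8 | (1S,2R)-2-[5-bromo-3-methoxy-2-(methoxymethoxy)phenyl]-1-{(2S,3R)-3-[(tert-butyldimethylsilyloxy)methyl]-7-methoxy-2-[3-methoxy-4-(triisopropylsilyloxy)phenyl]-2,3-dihydro-1-benzofuran-5-yl}propane-1,3-diol | COc1cc([C@H]2Oc3c(OC)cc([C@@H](O)[C@@H](CO)c4cc(Br)cc(OC)c4OCOC)cc3[C@@H]2CO[Si](C)(C)C(C)(C)C)ccc1O[Si](C(C)C)(C(C)C)C(C)C
F10 | step 8 | diol with both (2S,3R)-dihydrobenzofurans, ring C 5-bromo, both hydroxymethyl groups free, phenolic TIPS ether kept | COc1cc([C@H]2Oc3c(OC)cc([C@H]4Oc5c(OC)cc(Br)cc5[C@@H]4CO)cc3[C@@H]2CO)ccc1O[Si](C(C)C)(C(C)C)C(C)C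
F11 | step 6 | 3-methoxy-4-(triisopropylsilyloxy)benzaldehyde | COc1cc(C=O)ccc1O[Si](C(C)C)(C(C)C)C(C)C
F12 | step 6 | (4S)-4-benzyl-3-[(2S,3S)-2-[5-bromo-3-methoxy-2-(methoxymethoxy)phenyl]-3-hydroxy-3-[3-methoxy-4-(triisopropylsilyloxy)phenyl]propanoyl]-1,3-oxazolidin-2-one | COc1cc([C@@H](O)[C@@H](C(=O)N2[C@@H](Cc3ccccc3)COC2=O)c4cc(Br)cc(OC)c4OCOC)ccc1O[Si](C(C)C)(C(C)C)C(C)C
F13 | step 6 | (1S,2R)-2-[5-bromo-3-methoxy-2-(methoxymethoxy)phenyl]-1-[3-methoxy-4-(triisopropylsilyloxy)phenyl]propane-1,3-diol | COc1cc([C@@H](O)[C@@H](CO)c2cc(Br)cc(OC)c2OCOC)ccc1O[Si](C(C)C)(C(C)C)C(C)C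
F14 | step 6 | [(2S,3R)-5-bromo-7-methoxy-2-[3-methoxy-4-(triisopropylsilyloxy)phenyl]-2,3-dihydro-1-benzofuran-3-yl]methanol | COc1cc([C@H]2Oc3c(OC)cc(Br)cc3[C@@H]2CO)ccc1O[Si](C(C)C)(C(C)C)C(C)C
F15 | step 9 | ring C 5-carbaldehyde analogue of 10 | COc1cc([C@H]2Oc3c(OC)cc([C@H]4Oc5c(OC)cc(C=O)cc5[C@@H]4CO[Si](C)(C)C(C)(C)C)cc3[C@@H]2CO[Si](C)(C)C(C)(C)C)ccc1O[Si](C(C)C)(C(C)C)C(C)C
F16 | step 9 | ring C 5-[(E)-2-(ethoxycarbonyl)ethenyl] analogue of 10 | COc1cc([C@H]2Oc3c(OC)cc([C@H]4Oc5c(OC)cc(/C=C/C(=O)OCC)cc5[C@@H]4CO[Si](C)(C)C(C)(C)C)cc3[C@@H]2CO[Si](C)(C)C(C)(C)C)ccc1O[Si](C(C)C)(C(C)C)C(C)C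
F17 | step 9 | ring C 5-[(E)-3-hydroxyprop-1-enyl] analogue of 10 (allylic alcohol free) | COc1cc([C@H]2Oc3c(OC)cc([C@H]4Oc5c(OC)cc(/C=C/CO)cc5[C@@H]4CO[Si](C)(C)C(C)(C)C)cc3[C@@H]2CO[Si](C)(C)C(C)(C)C)ccc1O[Si](C(C)C)(C(C)C)C(C)C
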